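**Plan**

- Retrosynthetic cuts, in order: the pyran O1–C8a bond (tertiary alkoxide for methoxide on a dimethoxyquinone); the quinone C7–C8 bond, traced back through a dienylketene to the C1–C4 bond of a cyclobutenone; the C4a–alkyne and C5–C6 bonds (two organolithium additions to dimethyl squarate); the carbinol C–CH2 bond (lithiation–borylation); the cyclohexene (Diels–Alder).
- Enabling feature: quinone atoms C8–C8a–C4a–C5 carry O, O, C, O and so form a squaric acid unit, and C6(OMe)=C7H is a 1-methoxyvinyl group. C8=O can therefore be a ketene carbon released from a 4-(1-methoxyvinyl)cyclobutenone, which closes onto the vinyl CH2.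
- Forward order: cyclohexene ring (Diels–Alder) → side chain with the tertiary propargylic carbinol → cyclobutenone → benzene ring (4π opening/6π closure) → Z-alkene → quinone → pyran ring last.
- Stereochemistry: the ring CH(Me) comes from an oxazolidinone-controlled Diels–Alder reaction; the quaternary ring carbon from enolate methylation anti to it; the carbinol from (R)-4-(trimethylsilyl)but-3-yn-2-ol by stereospecific lithiation–borylation, its C–O bond never being broken afterwards.

Key step: step 12

Assumption: acrylimide 1 is taken as a catalogue compound (it is otherwise one N-acylation from (S)-4-benzyloxazolidin-2-one), diene 2 is used as the E-rich commercial isomer mixture, the Z isomer being too slow a diene to compete, and the silylated butynol of step 7 is bought as the single R enantiomer.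

**Route**

Step 1
Reactants: 1 (4S)-4-benzyl-3-(prop-2-enoyl)-1,3-oxazolidin-2-one; 2 (3E)-3-methylpenta-1,3-diene
Product: 3 (4S)-4-benzyl-3-{[(1R,2R)-2,3-dimethylcyclohex-3-en-1-yl]carbonyl}-1,3-oxazolidin-2-one
Conditions: Et2AlCl (1.4 equiv), excess 2, CH2Cl2, −100 → −78 °C; 1 M HCl
Reagents that add atoms: none
Why: Auxiliary-controlled Diels–Alder reaction: the Et2AlCl-chelated s-cis acrylimide should add endo on the face opposite the benzyl group, the methyl-bearing diene terminus bonding to the α-carbon ("ortho" rule), which sets the ring CH(Me) centre as R in the cis adduct; regio- and stereoisomers are diastereomers and should be removable by chromatography or crystallisation.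

Step 2
Reactants: 3
Product: 4 ethyl (1R,2R)-2,3-dimethylcyclohex-3-ene-1-carboxylate
Conditions: EtMgBr, EtOH, THF, 0 °C → rt
Reagents that add atoms: ethanol, CCO (delivered as bromomagnesium ethoxide, CCO[Mg]Br)
Why: Exocyclic acyl transfer from the imide to the magnesium alkoxide (auxiliary transesterification) should free the ester and the recoverable auxiliary; any epimerisation at C1 is harmless because that centre is enolised in the next step.

Step 3
Reactants: 4
Product: 6 ethyl (1R,2S)-1,2,3-trimethylcyclohex-3-ene-1-carboxylate, via lithium enolate 5 (not isolated)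
Conditions: LiN(i-Pr)2, THF, −78 °C; MeI, DMPU, −78 → −20 °C
Reagents that add atoms: iodomethane, CI
Why: Ester enolate alkylation: in the exocyclic enolate the C2 methyl is held pseudoaxial by allylic strain (against the enolate oxygens and the C3 methyl), so iodomethane should enter anti to it and create the quaternary centre with the new methyl trans to the C2 methyl and the carboxyl group cis to it.

Step 4
Reactants: 6
Product: 7 (1R,2S)-1,2,3-trimethylcyclohex-3-ene-1-carbaldehyde
Conditions: i-Bu2AlH (1.1 equiv), CH2Cl2, −78 °C; MeOH, aq. KNaC4H4O6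
Reagents that add atoms: none
Why: Partial reduction of a hindered α-quaternary ester: the tetrahedral aluminate should persist at −78 °C and collapse to the aldehyde only on work-up, and no epimerisable centre lies next to the carbonyl.

Step 5
Reactants: 7
Product: 8 (3S,4S)-4-ethenyl-2,3,4-trimethylcyclohex-1-ene
Conditions: Ph3PCH3Br, KOt-Bu, THF, 0 °C → rt
Reagents that add atoms: methyltriphenylphosphonium bromide, C[P+](c1ccccc1)(c1ccccc1)c1ccccc1.[Br-]
Why: Wittig methylenation of a non-enolisable aldehyde with the small unstabilised ylide should tolerate the neighbouring quaternary carbon.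

Step 6
Reactants: 8
Product: 9 4,4,5,5-tetramethyl-2-{2-[(1R,2R)-1,2,3-trimethylcyclohex-3-en-1-yl]ethyl}-1,3,2-dioxaborolane
Conditions: HBpin, [Ir(cod)Cl]2 (1.5 mol%), dppm (3 mol%), CH2Cl2, rt
Reagents that add atoms: pinacolborane, CC1(C)OBOC1(C)C
Why: Iridium-catalysed hydroboration with pinacolborane is anti-Markovnikov and should select the monosubstituted alkene, leaving the trisubstituted ring alkene untouched.

Step 7
Reactants: 10 (2R)-4-(trimethylsilyl)but-3-yn-2-ol
Product: 11 (2R)-4-(trimethylsilyl)but-3-yn-2-yl N,N-diisopropylcarbamate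
Conditions: i-Pr2NCOCl, Et3N, CH2Cl2, reflux
Reagents that add atoms: N,N-diisopropylcarbamoyl chloride, CC(C)N(C(C)C)C(Cl)=O
Why: O-Carbamoylation of the secondary alcohol installs the directing and leaving group for lithiation without touching the stereocentre.

Step 8
Reactants: 11; 9
Product: 16 (3S)-3-methyl-5-[(1S,2R)-1,2,3-trimethylcyclohex-3-en-1-yl]pent-1-yn-3-ol, via lithiated carbamate 12 (not isolated), via boronate complex 13 (not isolated), via tertiary boronic ester 14 (not isolated), via silylalkynol 15 (not isolated)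
Conditions: 11 (1.3 equiv), s-BuLi, TMEDA, Et2O, −78 °C; 9, −78 °C; MgBr2·OEt2, −78 °C → rt; NaOH, H2O2, THF, 0 °C → rt; K2CO3, MeOH, rt
Reagents that add atoms: hydrogen peroxide, OO
Why: Lithiation–borylation: deprotonation α to the carbamate and capture by the boronic ester should both proceed with retention, the anti-periplanar 1,2-metallate shift then expels the carbamate with inversion, and stereoretentive C–B oxidation puts the hydroxyl where the boron sat, so that overall the alkyl group replaces the original hydrogen with retention and protodesilylation leaves the (S)-tertiary propargylic alcohol.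

Step 9
Reactants: 16
Product: 17 trimethyl({(3S)-3-methyl-5-[(1S,2R)-1,2,3-trimethylcyclohex-3-en-1-yl]pent-1-yn-3-yl}oxy)silane
Conditions: Me3SiCl, imidazole, DMF, rt
Reagents that add atoms: chlorotrimethylsilane, C[Si](C)(C)Cl
Why: Silylation masks the tertiary hydroxyl for the acetylide addition and the anhydride-triggered rearrangement, and the ether is labile enough to fall off in the later aqueous oxidation.

Step 10
Reactants: 18 3,4-dimethoxycyclobut-3-ene-1,2-dione (dimethyl squarate); 19 methoxyethene (methyl vinyl ether)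
Product: 22 2,3,4-trimethoxy-4-(1-methoxyethenyl)cyclobut-2-en-1-one (racemic), via methoxyvinyllithium 20 (not isolated), via lithium alkoxide 21 (not isolated)
Conditions: 19, t-BuLi, THF, −78 → 0 °C; 18, THF, −78 °C; MeOTf, −78 → 0 °C
Reagents that add atoms: methyl trifluoromethanesulfonate, COS(=O)(=O)C(F)(F)F
Why: α-Lithiation of the enol ether, 1,2-addition of the vinyllithium to one carbonyl of the squaric ester and in situ O-methylation of the alkoxide should give the protected 4-alkenylcyclobutenone.

Step 11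
Reactants: 17; 22
Product: 25 2,4-dimethoxy-4-(1-methoxyethenyl)-3-{(3S)-3-methyl-3-[(trimethylsilyl)oxy]-5-[(1S,2R)-1,2,3-trimethylcyclohex-3-en-1-yl]pent-1-yn-1-yl}cyclobut-2-en-1-one (both C4 epimers), via lithium acetylide 23 (not isolated), via alkoxide adduct 24 (not isolated)
Conditions: 17, n-BuLi, THF, −78 °C; 22, −78 °C; (CF3CO)2O, −78 °C; aq. NaHCO3
Reagents that add atoms: water, O
Why: 1,2-Addition of the acetylide to the remaining carbonyl, then trifluoroacetylation, ionisation to the dimethoxy-stabilised cyclobutenyl cation and hydrolysis at its distal carbon (1,3-carbonyl transposition) should place the alkyne on C3 and the carbonyl next to the methoxy-bearing C2, while the cold anhydrous conditions and bicarbonate quench spare the enol ether.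

Step 12
Reactants: 25
Product: 28 2,4,5-trimethoxy-3-{(3S)-3-methyl-3-[(trimethylsilyl)oxy]-5-[(1S,2R)-1,2,3-trimethylcyclohex-3-en-1-yl]pent-1-yn-1-yl}phenol, via dienylketene 26 (not isolated), via cyclohexadienone 27 (not isolated)
Conditions: toluene (degassed), 110 °C
Reagents that add atoms: none
Why: On heating, the cyclobutenone should undergo conrotatory 4π-electrocyclic opening of its C1–C4 bond, the C4 methoxy donor rotating outward so that the 1-methoxyvinyl group turns inward and ends cis to the ketene in 26. The ketene carbon then bonds to the vinyl CH2 in a thermal disrotatory 6π-electrocyclisation that closes the six-membered carbocycle (the new bond is the later quinone C7–C8 bond, the ketene carbon becoming C8), and dienone 27 tautomerises to the phenol, aromatisation making the cascade irreversible. The closest known reaction type is the thermal ring expansion of squarate-derived 4-alkenyl-4-alkoxy(or hydroxy)cyclobutenones to hydroquinone derivatives. No stereocentre is created: the cyclobutenone C4 centre (both epimers) is destroyed and the three side-chain centres are remote from the reacting π-system. The step needs torquoselectivity and regiocontrol; the first is secured by the alkoxy group at C4 (a wrongly rotated ketene can only re-close), the second by the order of the two organolithium additions in steps 10 and 11, which places OH, OMe, alkyne, OMe, OMe and H unambiguously around the new ring. The alkyne on C3 cannot reach the ketene carbon, so only the vinyl group cyclises.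

Step 13
Reactants: 28
Product: 29 2,4,5-trimethoxy-3-{(1Z,3S)-3-methyl-3-[(trimethylsilyl)oxy]-5-[(1S,2R)-1,2,3-trimethylcyclohex-3-en-1-yl]pent-1-en-1-yl}phenol
Conditions: H2 (1 atm), Pd/CaCO3 poisoned with Pb(OAc)2, quinoline, EtOAc, rt
Reagents that add atoms: none
Why: Lindlar-type semihydrogenation: syn delivery of hydrogen to the alkyne should give the Z alkene needed for the later ring closure, and is run before quinone formation because a quinone would itself be reduced; the trisubstituted ring alkene is inert.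

Step 14
Reactants: 29
Product: 30 3-{(1Z,3S)-3-hydroxy-3-methyl-5-[(1S,2R)-1,2,3-trimethylcyclohex-3-en-1-yl]pent-1-en-1-yl}-2,5-dimethoxycyclohexa-2,5-diene-1,4-dione
Conditions: (NH4)2Ce(NO3)6 (2.2 equiv), MeCN/H2O, 0 °C
Reagents that add atoms: water, O
Why: Oxidative demethylation of the para-methoxyphenol by tetravalent cerium should give the para-quinone within minutes, and the acidic aqueous medium should hydrolyse the tertiary trimethylsilyl ether, the short cold exposure sparing both alkenes.

Step 15
Reactants: 30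
Product: 31 (2S)-6-methoxy-2-methyl-2-{2-[(1S,2R)-1,2,3-trimethylcyclohex-3-en-1-yl]ethyl}-2H-chromene-5,8-dione
Conditions: Cs2CO3 (0.5 equiv), 4 Å molecular sieves, MeCN, rt
Reagents that add atoms: none
Why: Intramolecular addition–elimination (vinylogous transesterification): the tertiary alkoxide should add to the methoxy-bearing C2 of the quinone (β-carbon of the C4 enone) in a six-membered closure enforced by the Z alkene and expel methoxide, and since the carbinol C–O bond is never broken the configuration is retained.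

**Compound list**

1 | (4S)-4-benzyl-3-(prop-2-enoyl)-1,3-oxazolidin-2-one | C=CC(=O)N1[C@@H](Cc2ccccc2)COC1=O | starting material
2 | (3E)-3-methylpenta-1,3-diene | C=C/C(C)=C/C | starting material
3 | (4S)-4-benzyl-3-{[(1R,2R)-2,3-dimethylcyclohex-3-en-1-yl]carbonyl}-1,3-oxazolidin-2-one | O=C([C@@H]1CCC=C(C)[C@@H]1C)N1[C@@H](Cc2ccccc2)COC1=O | intermediate
4 | ethyl (1R,2R)-2,3-dimethylcyclohex-3-ene-1-carboxylate | CCOC(=O)[C@@H]1CCC=C(C)[C@@H]1C | intermediate
5 | lithium enolate of 4 | CCOC(O[Li])=C1CCC=C(C)[C@@H]1C | intermediate (not isolated)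
6 | ethyl (1R,2S)-1,2,3-trimethylcyclohex-3-ene-1-carboxylate | CCOC(=O)[C@]1(C)CCC=C(C)[C@@H]1C | intermediate
7 | (1R,2S)-1,2,3-trimethylcyclohex-3-ene-1-carbaldehyde | O=C[C@]1(C)CCC=C(C)[C@@H]1C | intermediate
8 | (3S,4S)-4-ethenyl-2,3,4-trimethylcyclohex-1-ene | C=C[C@]1(C)CCC=C(C)[C@@H]1C | intermediate
9 | 4,4,5,5-tetramethyl-2-{2-[(1R,2R)-1,2,3-trimethylcyclohex-3-en-1-yl]ethyl}-1,3,2-dioxaborolane | CC1(C)OB(CC[C@]2(C)CCC=C(C)[C@@H]2C)OC1(C)C | intermediate
10 | (2R)-4-(trimethylsilyl)but-3-yn-2-ol | C[C@@H](O)C#C[Si](C)(C)C | starting material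
11 | (2R)-4-(trimethylsilyl)but-3-yn-2-yl N,N-diisopropylcarbamate | C[C@@H](OC(=O)N(C(C)C)C(C)C)C#C[Si](C)(C)C | intermediate
12 | α-lithiated carbamate from 11 (configuration retained) | C[C@@]([Li])(OC(=O)N(C(C)C)C(C)C)C#C[Si](C)(C)C | intermediate (not isolated)
13 | lithium boronate complex of 12 and 9 | C[C@@]([B-]1(CC[C@]2(C)CCC=C(C)[C@@H]2C)OC(C)(C)C(C)(C)O1)(OC(=O)N(C(C)C)C(C)C)C#C[Si](C)(C)C.[Li+] | intermediate (not isolated)
14 | 4,4,5,5-tetramethyl-2-{(3R)-3-methyl-1-(trimethylsilyl)-5-[(1S,2R)-1,2,3-trimethylcyclohex-3-en-1-yl]pent-1-yn-3-yl}-1,3,2-dioxaborolane | C[Si](C)(C)C#C[C@](C)(CC[C@]1(C)CCC=C(C)[C@@H]1C)B1OC(C)(C)C(C)(C)O1 | intermediate (not isolated)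
15 | (3S)-3-methyl-1-(trimethylsilyl)-5-[(1S,2R)-1,2,3-trimethylcyclohex-3-en-1-yl]pent-1-yn-3-ol | C[Si](C)(C)C#C[C@](C)(CC[C@]1(C)CCC=C(C)[C@@H]1C)O | intermediate (not isolated)
16 | (3S)-3-methyl-5-[(1S,2R)-1,2,3-trimethylcyclohex-3-en-1-yl]pent-1-yn-3-ol | C#C[C@](C)(CC[C@]1(C)CCC=C(C)[C@@H]1C)O | intermediate
17 | trimethyl({(3S)-3-methyl-5-[(1S,2R)-1,2,3-trimethylcyclohex-3-en-1-yl]pent-1-yn-3-yl}oxy)silane | C#C[C@](C)(CC[C@]1(C)CCC=C(C)[C@@H]1C)O[Si](C)(C)C | intermediate
18 | 3,4-dimethoxycyclobut-3-ene-1,2-dione (dimethyl squarate) | COC1=C(OC)C(=O)C1=O | starting material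
19 | methoxyethene (methyl vinyl ether) | COC=C | starting material
20 | (1-methoxyethenyl)lithium | [Li]C(=C)OC | intermediate (not isolated)
21 | lithium 2,3-dimethoxy-1-(1-methoxyethenyl)-4-oxocyclobut-2-en-1-olate (racemic) | [Li]OC1(C(=C)OC)C(OC)=C(OC)C1=O | intermediate (not isolated)
22 | 2,3,4-trimethoxy-4-(1-methoxyethenyl)cyclobut-2-en-1-one (racemic) | COC(=C)C1(OC)C(OC)=C(OC)C1=O | intermediate
23 | lithium acetylide of 17 | [Li]C#C[C@](C)(CC[C@]1(C)CCC=C(C)[C@@H]1C)O[Si](C)(C)C | intermediate (not isolated)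
24 | lithium alkoxide from 1,2-addition of 23 to 22 (ring stereoisomers) | [Li]OC1(C#C[C@](C)(CC[C@]2(C)CCC=C(C)[C@@H]2C)O[Si](C)(C)C)C(OC)=C(OC)C1(OC)C(=C)OC | intermediate (not isolated)
25 | 2,4-dimethoxy-4-(1-methoxyethenyl)-3-{(3S)-3-methyl-3-[(trimethylsilyl)oxy]-5-[(1S,2R)-1,2,3-trimethylcyclohex-3-en-1-yl]pent-1-yn-1-yl}cyclobut-2-en-1-one (both C4 epimers) | O=C1C(OC)=C(C#C[C@](C)(CC[C@]2(C)CCC=C(C)[C@@H]2C)O[Si](C)(C)C)C1(OC)C(=C)OC | intermediate
26 | dienylketene from ring opening of 25 (methoxyvinyl cis to the ketene-bearing carbon) | O=C=C(OC)/C(C#C[C@](C)(CC[C@]1(C)CCC=C(C)[C@@H]1C)O[Si](C)(C)C)=C(/OC)C(=C)OC | intermediate (not isolated)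
27 | 2,4,5-trimethoxy-3-alkynylcyclohexa-2,4-dien-1-one (keto tautomer of 28) | O=C1CC(OC)=C(OC)C(C#C[C@](C)(CC[C@]2(C)CCC=C(C)[C@@H]2C)O[Si](C)(C)C)=C1OC | intermediate (not isolated)
28 | 2,4,5-trimethoxy-3-{(3S)-3-methyl-3-[(trimethylsilyl)oxy]-5-[(1S,2R)-1,2,3-trimethylcyclohex-3-en-1-yl]pent-1-yn-1-yl}phenol | COc1cc(O)c(OC)c(C#C[C@](C)(CC[C@]2(C)CCC=C(C)[C@@H]2C)O[Si](C)(C)C)c1OC | intermediate
29 | 2,4,5-trimethoxy-3-{(1Z,3S)-3-methyl-3-[(trimethylsilyl)oxy]-5-[(1S,2R)-1,2,3-trimethylcyclohex-3-en-1-yl]pent-1-en-1-yl}phenol | COc1cc(O)c(OC)c(/C=C\[C@](C)(CC[C@]2(C)CCC=C(C)[C@@H]2C)O[Si](C)(C)C)c1OC | intermediate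
30 | 3-{(1Z,3S)-3-hydroxy-3-methyl-5-[(1S,2R)-1,2,3-trimethylcyclohex-3-en-1-yl]pent-1-en-1-yl}-2,5-dimethoxycyclohexa-2,5-diene-1,4-dione | COC1=CC(=O)C(OC)=C(/C=C\[C@](C)(CC[C@]2(C)CCC=C(C)[C@@H]2C)O)C1=O | intermediate
31 | (2S)-6-methoxy-2-methyl-2-{2-[(1S,2R)-1,2,3-trimethylcyclohex-3-en-1-yl]ethyl}-2H-chromene-5,8-dione | COC1=CC(=O)C2=C(C=C[C@](C)(CC[C@]3(C)CCC=C(C)[C@@H]3C)O2)C1=O | target

**Count and risks**

Total steps: 15. Longest linear sequence: 13 (steps 1–6, 8, 9, 11–15).

Steps most likely to fail: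

1. Step 8. The lithiated propargylic carbamate may racemise before it is captured, or borylation and migration may run through the allenyl position, eroding the carbinol configuration or diverting material to allenes. The fallback sets out from 8 and comes back at 16. Hydroboration of 8 with 9-BBN and B-alkyl Suzuki–Miyaura coupling (Pd(dppf)Cl2, Cs2CO3, DMF/THF/H2O) with (E)-3-iodobut-2-en-1-ol should give (2E)-3-methyl-5-[(1S,2R)-1,2,3-trimethylcyclohex-3-en-1-yl]pent-2-en-1-ol F1. Sharpless epoxidation (Ti(Oi-Pr)4, L-(+)-diethyl tartrate, t-BuOOH, CH2Cl2, −20 °C) should then give the (2S,3S)-epoxy alcohol F2, and PPh3/CCl4 the epoxy chloride F3. Treatment of F3 with n-BuLi (3 equiv, THF, −40 °C) should open the epoxide by double elimination to the tertiary propargylic alcohol 16, the carbinol C–O bond staying intact.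

2. Step 1. The two methyl groups of the diene direct to opposite regiochemistry, so bonding of the unsubstituted diene terminus to the α-carbon, together with incomplete endo or facial control, may leave isomers that are hard to remove. The fallback does not start from 1 and 2 but from commercial Hagemann's ester, ethyl 2-methyl-4-oxocyclohex-2-ene-1-carboxylate F4, and comes back at 6. C3-methylation (NaOEt, MeI, EtOH) should give ethyl 2,3-dimethyl-4-oxocyclohex-2-ene-1-carboxylate F5, which sets the methyl positions unambiguously. CBS reduction ((R)-2-methyl-CBS-oxazaborolidine, BH3·SMe2) should give the (4S)-allylic alcohol F6 as C1 epimers. Reductive 1,3-transposition by a Mitsunobu reaction with 2-nitrobenzenesulfonylhydrazide (PPh3, DEAD, −30 °C → rt; allylic diazene, loss of N2) should deliver hydrogen to C2 anti to the original hydroxyl and give ethyl (2R)-2,3-dimethylcyclohex-3-ene-1-carboxylate F7 as C1 epimers. Enolisation erases C1, so the conditions of step 3 should convert F7 into 6.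

3. Step 13. The alkyne lies between a 2,6-disubstituted arene and a quaternary carbon, so hydrogen uptake may stall, or over-reduction and Z-to-E isomerisation may set in. The fallback sets out from 17 and comes back at 29. Iodination (N-iodosuccinimide, AgNO3 cat., acetone) should give the iodoalkyne F8, and diimide reduction (2-nitrobenzenesulfonylhydrazide, Et3N) the (Z)-iodoalkene F9. Iodine–lithium exchange (t-BuLi, Et2O, −78 °C), addition of the Z-vinyllithium to 22 and the anhydride-triggered transposition of step 11 should give the Z-alkenylcyclobutenone F10. Heating F10 as in step 12 should give 29 directly.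

Further compounds
F1 | step 8 | (2E)-3-methyl-5-[(1S,2R)-1,2,3-trimethylcyclohex-3-en-1-yl]pent-2-en-1-ol | OC/C=C(C)/CC[C@]1(C)CCC=C(C)[C@@H]1C
F2 | step 8 | [(2S,3S)-3-methyl-3-{2-[(1S,2R)-1,2,3-trimethylcyclohex-3-en-1-yl]ethyl}oxiran-2-yl]methanol | OC[C@@H]1O[C@@]1(C)CC[C@]2(C)CCC=C(C)[C@@H]2C
F3 | step 8 | (2S,3R)-3-(chloromethyl)-2-methyl-2-{2-[(1S,2R)-1,2,3-trimethylcyclohex-3-en-1-yl]ethyl}oxirane | ClC[C@@H]1O[C@@]1(C)CC[C@]2(C)CCC=C(C)[C@@H]2C
F4 | step 1 | ethyl 2-methyl-4-oxocyclohex-2-ene-1-carboxylate (Hagemann's ester, commercial) | CCOC(=O)C1CCC(=O)C=C1C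
F5 | step 1 | ethyl 2,3-dimethyl-4-oxocyclohex-2-ene-1-carboxylate (racemic) | CCOC(=O)C1CCC(=O)C(C)=C1C
F6 | step 1 | ethyl (4S)-4-hydroxy-2,3-dimethylcyclohex-2-ene-1-carboxylate (C1 epimers) | CCOC(=O)C1CC[C@H](O)C(C)=C1C
F7 | step 1 | ethyl (2R)-2,3-dimethylcyclohex-3-ene-1-carboxylate (C1 epimers) | CCOC(=O)C1CCC=C(C)[C@@H]1C
F8 | step 13 | ({(3S)-1-iodo-3-methyl-5-[(1S,2R)-1,2,3-trimethylcyclohex-3-en-1-yl]pent-1-yn-3-yl}oxy)trimethylsilane | IC#C[C@](C)(CC[C@]1(C)CCC=C(C)[C@@H]1C)O[Si](C)(C)C
F9 | step 13 | ({(1Z,3S)-1-iodo-3-methyl-5-[(1S,2R)-1,2,3-trimethylcyclohex-3-en-1-yl]pent-1-en-3-yl}oxy)trimethylsilane | I/C=C\[C@](C)(CC[C@]1(C)CCC=C(C)[C@@H]1C)O[Si](C)(C)C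
F10 | step 13 | 2,4-dimethoxy-4-(1-methoxyethenyl)-3-{(1Z,3S)-3-methyl-3-[(trimethylsilyl)oxy]-5-[(1S,2R)-1,2,3-trimethylcyclohex-3-en-1-yl]pent-1-en-1-yl}cyclobut-2-en-1-one (both C4 epimers) | O=C1C(OC)=C(/C=C\[C@](C)(CC[C@]2(C)CCC=C(C)[C@@H]2C)O[Si](C)(C)C)C1(OC)C(=C)OC
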